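**Retrosynthetic overview**

- Target 25 ← allylic oxidation of the isopropenyl methyl group (SeO2, then MnO2) of 23 ← O3-acylation and removal of a temporary C4 bromine from alcohol 21.
- 21 ← bromoaryne 19 (from silyl triflate 11) + α-silyloxy aldehyde 17 in one flask: the O1–C7a and C3–C3a bonds form together and close the dihydrofuran ring onto the benzene ring already present in 1 (the only ring-forming event).
- Enabling feature: O1 and C3 sit on the adjacent ring carbons C7a and C3a, and C3 carries oxygen, so O1–C2–C3 is an α-oxido aldehyde (nucleophilic O, electrophilic C) spanning a C3a≡C7a triple bond; C4–H beside C3a can hold a bromine that steers the addition and is later replaced by hydrogen.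
- 11 ← 1-(2-bromo-4-hydroxyphenyl)ethanone 1 (carbamate, CBS reduction, silylation between O and Br, triflation, esterification with acid 10); 17 ← prenol 12 (Sharpless epoxidation, epoxide-to-allylic-diol isomerisation, silylation, Swern oxidation).

Key step: step 10

Remark: the SMILES is read as (2R,3S) in the ring with the C2 and C3 substituents trans, R at the aryl carbinol and R at the α-carbon of the 2-methylbutanoate; the route is built for this isomer.

**Route**

Step 1
Reactants: 1 1-(2-bromo-4-hydroxyphenyl)ethanone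
Product: 2 4-acetyl-3-bromophenyl propan-2-ylcarbamate
Conditions: iPrNCO, Et3N (cat.), CH2Cl2, rt
Reagents that add atoms: isopropyl isocyanate CC(C)N=C=O
Why: Base-catalysed addition of the phenol to the isocyanate gives the O-aryl N-isopropylcarbamate, which later directs metalation and can be removed under mild base; no stereocentre is formed.

Step 2
Reactants: 2 4-acetyl-3-bromophenyl propan-2-ylcarbamate
Product: 3 3-bromo-4-[(1R)-1-hydroxyethyl]phenyl propan-2-ylcarbamate
Conditions: (3aS)-1-methyl-3,3-diphenyltetrahydro-1H,3H-pyrrolo[1,2-c][1,3,2]oxazaborole (cat.), BH3·SMe2, THF, −20 °C; MeOH quench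
Reagents that add atoms: none
Why: Corey–Bakshi–Shibata reduction: the ketone binds the oxazaborolidine with the large ortho-bromoaryl group turned away from the catalyst and the N-bound borane delivers hydride to one face, the (S)-catalyst giving the (R)-carbinol as with other aryl methyl ketones.

Step 3
Reactants: 3 3-bromo-4-[(1R)-1-hydroxyethyl]phenyl propan-2-ylcarbamate
Product: 7 3-bromo-4-[(1R)-1-hydroxyethyl]-2-(trimethylsilyl)phenyl propan-2-ylcarbamate, via bis-silyl carbamate 4 (not isolated), via aryllithium 5 (not isolated), via tris-silyl carbamate 6 (not isolated)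
Conditions: Me3SiOTf, TMEDA, Et2O, 0 °C → rt; then Me3SiCl, LiN(iPr)2, THF, −78 °C; aq. citric acid, MeOH
Reagents that add atoms: chlorotrimethylsilane C[Si](C)(C)Cl (aryl C–Si of 7); trimethylsilyl trifluoromethanesulfonate C[Si](C)(C)OS(=O)(=O)C(F)(F)F (N–Si and O–Si groups of 4 to 6 only, lost on work-up)
Why: Directed ortho-metalation of an in situ N-silylated O-aryl carbamate: the C–H between the carbamate oxygen and bromine is the most acidic, the amide base does not exchange bromine, and the chlorosilane already present silylates aryllithium 5 before loss of LiBr or halogen migration, while the mild acidic work-up strips only the N- and O-silyl groups.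

Step 4
Reactants: 7 3-bromo-4-[(1R)-1-hydroxyethyl]-2-(trimethylsilyl)phenyl propan-2-ylcarbamate
Product: 9 3-bromo-4-[(1R)-1-hydroxyethyl]-2-(trimethylsilyl)phenyl trifluoromethanesulfonate, via silylphenol 8 (not isolated)
Conditions: DBU, Et2NH, MeCN, 40 °C; then PhNTf2, rt
Reagents that add atoms: N-phenyl-bis(trifluoromethanesulfonimide) O=S(=O)(N(c1ccccc1)S(=O)(=O)C(F)(F)F)C(F)(F)F
Why: DBU-induced E1cB cleavage of the secondary carbamate releases the phenoxide of 8 (the isocyanate is scavenged by diethylamine as a urea), which is triflated in the same flask by a mild reagent that leaves the neutral secondary alcohol alone; this is the standard carbamate route to ortho-silylaryl triflates.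

Step 5
Reactants: 9 3-bromo-4-[(1R)-1-hydroxyethyl]-2-(trimethylsilyl)phenyl trifluoromethanesulfonate; 10 (2R)-2-methylbutanoic acid
Product: 11 (1R)-1-[2-bromo-4-{[(trifluoromethyl)sulfonyl]oxy}-3-(trimethylsilyl)phenyl]ethyl (2R)-2-methylbutanoate
Conditions: N-(3-dimethylaminopropyl)-N'-ethylcarbodiimide hydrochloride, 4-(dimethylamino)pyridine (cat.), CH2Cl2, 0 °C → rt
Reagents that add atoms: none
Why: Steglich esterification acylates the carbinol oxygen, so the carbinol configuration is retained and the α-centre of the acid is not exposed to enolising conditions.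

Step 6
Reactants: 12 3-methylbut-2-en-1-ol (prenol)
Product: 13 [(2S)-3,3-dimethyloxiran-2-yl]methanol
Conditions: Ti(OiPr)4 (cat.), diisopropyl L-(+)-tartrate (cat.), t-BuOOH, 4 Å molecular sieves, CH2Cl2, −20 °C
Reagents that add atoms: tert-butyl hydroperoxide CC(C)(C)OO
Why: Sharpless asymmetric epoxidation; with the L-(+)-tartrate the titanium-bound peroxide delivers oxygen to the face that gives the (S)-epoxy alcohol (same facial sense as geraniol to (2S,3S)-epoxygeraniol).

Step 7
Reactants: 13 [(2S)-3,3-dimethyloxiran-2-yl]methanol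
Product: 14 (2R)-3-methylbut-3-ene-1,2-diol
Conditions: Ti(OiPr)4 (1.5 equiv), CH2Cl2, rt; aq. tartaric acid
Reagents that add atoms: none
Why: Titanium alkoxide-mediated isomerisation of a 2,3-epoxy alcohol to an allylic diol: the hydroxyl-bound Lewis acid opens the tertiary C3–O bond and a methyl proton is lost, so C2 and its C–O bond are untouched (S becomes R by priority change only).

Step 8
Reactants: 14 (2R)-3-methylbut-3-ene-1,2-diol
Product: 15 (2R)-3-methylbut-3-ene-1,2-diyl bis(triethylsilyl) ether
Conditions: Et3SiCl, imidazole, DMF, 0 °C → rt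
Reagents that add atoms: chlorotriethylsilane CC[Si](CC)(CC)Cl
Why: Standard imidazole-mediated silylation of both hydroxyl groups; no stereocentre is touched.

Step 9
Reactants: 15 (2R)-3-methylbut-3-ene-1,2-diyl bis(triethylsilyl) ether
Product: 17 (2R)-3-methyl-2-[(triethylsilyl)oxy]but-3-enal, via alkoxysulfonium chloride 16 (not isolated)
Conditions: (COCl)2, DMSO, CH2Cl2, −78 → −40 °C; Et3N, −78 °C; cold pH 7 buffer
Reagents that add atoms: none
Why: Swern oxidation applied directly to the bis-silyl ether: activated DMSO cleaves only the unhindered primary triethylsilyl ether to give 16, which collapses to the aldehyde on addition of amine, leaving the secondary silyl ether and the α-centre intact if the quench is kept cold.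

Step 10
Reactants: 11 (1R)-1-[2-bromo-4-{[(trifluoromethyl)sulfonyl]oxy}-3-(trimethylsilyl)phenyl]ethyl (2R)-2-methylbutanoate; 17 (2R)-3-methyl-2-[(triethylsilyl)oxy]but-3-enal
Product: 21 (1R)-1-[(2R,3S)-4-bromo-3-hydroxy-2-(prop-1-en-2-yl)-2,3-dihydro-1-benzofuran-5-yl]ethyl (2R)-2-methylbutanoate, via potassium alkoxide 18 (not isolated), via bromoaryne 19 (not isolated), via aryl anion 20 (not isolated)
Conditions: KF, 18-crown-6, THF, 0 °C → rt, 11 added slowly to 17 (1.5 equiv); H2O quench
Reagents that add atoms: none
Why: Proposed new method: fluoride removes the triethylsilyl group of 17 to give alkoxide 18 and, by attack at the aryl silicon with loss of triflate, generates 3-bromoaryne 19; 18 adds through oxygen to the aryne carbon remote from bromine and the resulting aryl anion 20 is caught at once by the neighbouring formyl group, so an α-oxido aldehyde is inserted across the triple bond as a formal [3+2] annulation, the closest known reaction types being the aryne annulations of N-sulfonyl α-amino ketones to 3-hydroxyindolines and of salicylaldehydes to xanthenols, not yet shown for an aliphatic α-hydroxy aldehyde. The O–aryl bond forms intermolecularly and the dihydrofuran ring then closes by 5-exo-trig addition of the aryl carbanion to the C=O group. Regiochemistry rests on the bromine beside the triple bond: the C–Br bond makes the distal aryne carbon the more linear and electrophilic one and stabilises negative charge on the carbon next to it, so oxygen goes para to the side chain (future C7a) and the carbanion arises at future C3a, where carbonyl capture should outrun loss of bromide. C2 comes unchanged from 17, and the new centre C3 is set by 1,2-induction in the ring closure: the carbonyl oxygen turns away from the isopropenyl group on C2 (the formyl hydrogen eclipses it instead), which should give the trans (3S) alkoxide. Chemoselectivity is needed against ene or [2+2] reactions of the aryne with the alkenes and against arylation of the product alkoxide; the anionic oxygen nucleophile should be far faster than a neutral π-system, and 17 is used in excess with slow addition of 11.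

Step 11
Reactants: 21 (1R)-1-[(2R,3S)-4-bromo-3-hydroxy-2-(prop-1-en-2-yl)-2,3-dihydro-1-benzofuran-5-yl]ethyl (2R)-2-methylbutanoate
Product: 22 (1R)-1-[(2R,3S)-4-bromo-3-[(3-methylbutanoyl)oxy]-2-(prop-1-en-2-yl)-2,3-dihydro-1-benzofuran-5-yl]ethyl (2R)-2-methylbutanoate
Conditions: (iPrCH2CO)2O, 4-(dimethylamino)pyridine, Et3N, CH2Cl2, 0 °C → rt
Reagents that add atoms: 3-methylbutanoic anhydride CC(C)CC(=O)OC(=O)CC(C)C
Why: Nucleophilic catalysis transfers the acyl group to the secondary benzylic oxygen with retention at C3, under basic conditions that avoid acid-induced dehydration to the benzofuran.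

Step 12
Reactants: 22 (1R)-1-[(2R,3S)-4-bromo-3-[(3-methylbutanoyl)oxy]-2-(prop-1-en-2-yl)-2,3-dihydro-1-benzofuran-5-yl]ethyl (2R)-2-methylbutanoate
Product: 23 (1R)-1-[(2R,3S)-3-[(3-methylbutanoyl)oxy]-2-(prop-1-en-2-yl)-2,3-dihydro-1-benzofuran-5-yl]ethyl (2R)-2-methylbutanoate
Conditions: Bu3SnH, azobisisobutyronitrile (cat.), toluene, 80 °C
Reagents that add atoms: none
Why: Radical chain hydrodebromination: the stannyl radical abstracts bromine and the aryl σ-radical (no 1,5-hydrogen within reach, cyclisation onto the alkene geometrically excluded) is reduced by the tin hydride kept at high concentration; the esters and the 1,1-disubstituted alkene are inert.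

Step 13
Reactants: 23 (1R)-1-[(2R,3S)-3-[(3-methylbutanoyl)oxy]-2-(prop-1-en-2-yl)-2,3-dihydro-1-benzofuran-5-yl]ethyl (2R)-2-methylbutanoate
Product: 24 (1R)-1-[(2R,3S)-2-(3-hydroxyprop-1-en-2-yl)-3-[(3-methylbutanoyl)oxy]-2,3-dihydro-1-benzofuran-5-yl]ethyl (2R)-2-methylbutanoate
Conditions: SeO2 (cat.), t-BuOOH, CH2Cl2, rt
Reagents that add atoms: tert-butyl hydroperoxide CC(C)(C)OO (terminal oxidant); selenium dioxide O=[Se]=O (catalytic oxygen carrier)
Why: Riley allylic oxidation (ene reaction of SeO2 at the terminal CH2, then [2,3]-sigmatropic shift): on a 1,1-disubstituted alkene the methyl group is oxidised in preference to the tertiary C2–H, giving the 2-substituted allylic alcohol; any enal formed alongside is converged in step 14.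

Step 14
Reactants: 24 (1R)-1-[(2R,3S)-2-(3-hydroxyprop-1-en-2-yl)-3-[(3-methylbutanoyl)oxy]-2,3-dihydro-1-benzofuran-5-yl]ethyl (2R)-2-methylbutanoate
Product: 25 (1R)-1-[(2R,3S)-3-[(3-methylbutanoyl)oxy]-2-(3-oxoprop-1-en-2-yl)-2,3-dihydro-1-benzofuran-5-yl]ethyl (2R)-2-methylbutanoate (CNP0154159.1)
Conditions: MnO2, CH2Cl2, rt
Reagents that add atoms: none
Why: MnO2 oxidises only the allylic alcohol, under neutral conditions that spare both benzylic esters and avoid base-induced elimination of the C3 acyloxy group from the γ-acidic enal.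

**Compound list**

1 | 1-(2-bromo-4-hydroxyphenyl)ethanone | CC(=O)c1ccc(O)cc1Br | starting material
2 | 4-acetyl-3-bromophenyl propan-2-ylcarbamate | CC(=O)c1ccc(OC(=O)NC(C)C)cc1Br | intermediate
3 | 3-bromo-4-[(1R)-1-hydroxyethyl]phenyl propan-2-ylcarbamate | C[C@@H](O)c1ccc(OC(=O)NC(C)C)cc1Br | intermediate
4 | 3-bromo-4-[(1R)-1-(trimethylsilyloxy)ethyl]phenyl propan-2-yl(trimethylsilyl)carbamate | C[C@@H](O[Si](C)(C)C)c1ccc(OC(=O)N(C(C)C)[Si](C)(C)C)cc1Br | intermediate (not isolated)
5 | 2-lithio derivative of 4 (lithium on the ring carbon between the carbamate oxygen and bromine) | C[C@@H](O[Si](C)(C)C)c1ccc(OC(=O)N(C(C)C)[Si](C)(C)C)c([Li])c1Br | intermediate (not isolated)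
6 | 3-bromo-2-(trimethylsilyl)-4-[(1R)-1-(trimethylsilyloxy)ethyl]phenyl propan-2-yl(trimethylsilyl)carbamate | C[C@@H](O[Si](C)(C)C)c1ccc(OC(=O)N(C(C)C)[Si](C)(C)C)c([Si](C)(C)C)c1Br | intermediate (not isolated)
7 | 3-bromo-4-[(1R)-1-hydroxyethyl]-2-(trimethylsilyl)phenyl propan-2-ylcarbamate | C[C@@H](O)c1ccc(OC(=O)NC(C)C)c([Si](C)(C)C)c1Br | intermediate
8 | 3-bromo-4-[(1R)-1-hydroxyethyl]-2-(trimethylsilyl)phenol | C[C@@H](O)c1ccc(O)c([Si](C)(C)C)c1Br | intermediate (not isolated)
9 | 3-bromo-4-[(1R)-1-hydroxyethyl]-2-(trimethylsilyl)phenyl trifluoromethanesulfonate | C[C@@H](O)c1ccc(OS(=O)(=O)C(F)(F)F)c([Si](C)(C)C)c1Br | intermediate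
10 | (2R)-2-methylbutanoic acid | CC[C@@H](C)C(=O)O | starting material
11 | (1R)-1-[2-bromo-4-{[(trifluoromethyl)sulfonyl]oxy}-3-(trimethylsilyl)phenyl]ethyl (2R)-2-methylbutanoate | CC[C@@H](C)C(=O)O[C@H](C)c1ccc(OS(=O)(=O)C(F)(F)F)c([Si](C)(C)C)c1Br | intermediate
12 | 3-methylbut-2-en-1-ol (prenol) | CC(C)=CCO | starting material
13 | [(2S)-3,3-dimethyloxiran-2-yl]methanol | CC1(C)O[C@H]1CO | intermediate
14 | (2R)-3-methylbut-3-ene-1,2-diol | C=C(C)[C@@H](O)CO | intermediate
15 | (2R)-3-methylbut-3-ene-1,2-diyl bis(triethylsilyl) ether | C=C(C)[C@@H](O[Si](CC)(CC)CC)CO[Si](CC)(CC)CC | intermediate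
16 | dimethyl{[(2R)-3-methyl-2-(triethylsilyloxy)but-3-en-1-yl]oxy}sulfonium chloride | C=C(C)[C@@H](O[Si](CC)(CC)CC)CO[S+](C)C.[Cl-] | intermediate (not isolated)
17 | (2R)-3-methyl-2-[(triethylsilyl)oxy]but-3-enal | C=C(C)[C@@H](O[Si](CC)(CC)CC)C=O | intermediate
18 | potassium (2R)-3-methyl-1-oxobut-3-en-2-olate | [K+].C=C(C)[C@@H]([O-])C=O | intermediate (not isolated)
19 | (1R)-1-(2-bromo-3,4-didehydrophenyl)ethyl (2R)-2-methylbutanoate (3-bromoaryne) | CC[C@@H](C)C(=O)O[C@H](C)C1=C(Br)C#CC=C1 | intermediate (not isolated)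
20 | potassium salt of the aryl anion at C3 of (1R)-1-[2-bromo-4-{[(2R)-3-methyl-1-oxobut-3-en-2-yl]oxy}phenyl]ethyl (2R)-2-methylbutanoate | [K+].CC[C@@H](C)C(=O)O[C@H](C)c1ccc(O[C@@H](C=O)C(C)=C)[c-]c1Br | intermediate (not isolated)
21 | (1R)-1-[(2R,3S)-4-bromo-3-hydroxy-2-(prop-1-en-2-yl)-2,3-dihydro-1-benzofuran-5-yl]ethyl (2R)-2-methylbutanoate | C=C(C)[C@H]1Oc2ccc([C@@H](C)OC(=O)[C@H](C)CC)c(Br)c2[C@@H]1O | intermediate
22 | (1R)-1-[(2R,3S)-4-bromo-3-[(3-methylbutanoyl)oxy]-2-(prop-1-en-2-yl)-2,3-dihydro-1-benzofuran-5-yl]ethyl (2R)-2-methylbutanoate | C=C(C)[C@H]1Oc2ccc([C@@H](C)OC(=O)[C@H](C)CC)c(Br)c2[C@@H]1OC(=O)CC(C)C | intermediate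
23 | (1R)-1-[(2R,3S)-3-[(3-methylbutanoyl)oxy]-2-(prop-1-en-2-yl)-2,3-dihydro-1-benzofuran-5-yl]ethyl (2R)-2-methylbutanoate | C=C(C)[C@H]1Oc2ccc([C@@H](C)OC(=O)[C@H](C)CC)cc2[C@@H]1OC(=O)CC(C)C | intermediate
24 | (1R)-1-[(2R,3S)-2-(3-hydroxyprop-1-en-2-yl)-3-[(3-methylbutanoyl)oxy]-2,3-dihydro-1-benzofuran-5-yl]ethyl (2R)-2-methylbutanoate | C=C(CO)[C@H]1Oc2ccc([C@@H](C)OC(=O)[C@H](C)CC)cc2[C@@H]1OC(=O)CC(C)C | intermediate
25 | (1R)-1-[(2R,3S)-3-[(3-methylbutanoyl)oxy]-2-(3-oxoprop-1-en-2-yl)-2,3-dihydro-1-benzofuran-5-yl]ethyl (2R)-2-methylbutanoate | C=C(C=O)[C@H]1Oc2ccc([C@@H](C)OC(=O)[C@H](C)CC)cc2[C@@H]1OC(=O)CC(C)C | target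

**Step count and risks**

Total step count: 14. Longest linear sequence: 10 steps (steps 1 to 5, then 10 to 14).

Steps most likely to fail:

1. Step 10 (proposed new method). What may go wrong: base-induced enolisation of the α-silyloxy β,γ-unsaturated aldehyde before capture (erosion of the C2 configuration, drift of the alkene into conjugation), further arylation of the product alkoxide, and insufficient facial selectivity in the ring closure. The fallback uses known chemistry, sets out from silyl triflate 11 and comes back at 21. Treatment of 11 with CsF in N,N-dimethylformamide should bring about the known insertion of the aryne into the formamide C=O bond, the amide oxygen adding remote from bromine, and aqueous work-up should hydrolyse the adduct to the salicylaldehyde (1R)-1-(2-bromo-3-formyl-4-hydroxyphenyl)ethyl (2R)-2-methylbutanoate F1. F1 would then be annulated with the sulfonium ylide made from (2-methylprop-2-en-1-yl)tetrahydrothiophenium bromide and Cs2CO3 in MeCN: Corey–Chaykovsky addition to the aldehyde to give the trans vinyl epoxide, which the neighbouring phenoxide opens at the allylic carbon with inversion, a known [4+1] route to trans-2,3-dihydrobenzofuran-3-ols. This should give 21 together with its trans diastereomer (1R)-1-[(2S,3R)-4-bromo-3-hydroxy-2-(prop-1-en-2-yl)-2,3-dihydro-1-benzofuran-5-yl]ethyl (2R)-2-methylbutanoate F2, separable because of the two side-chain centres; a chiral sulfide in place of tetrahydrothiophene is the option for facial control. In this fallback O1–C2 and C2–C3 are the bonds made last and aldehyde 17 is not needed.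

2. Step 9. What may go wrong: amine-promoted migration of the double bond into conjugation or epimerisation of the new α-silyloxy aldehyde during the oxidation, and silyl migration. The fallback sets out from 15 and comes back at 17, uncoupling deprotection from oxidation and avoiding any amine base. The primary silyl ether of 15 would be removed selectively (HF·pyridine, pyridine, THF, 0 °C) to give (2R)-3-methyl-2-[(triethylsilyl)oxy]but-3-en-1-ol F3, which would be oxidised with Dess–Martin periodinane and NaHCO3 in CH2Cl2 at 0 °C to 17 and used at once.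

3. Step 13. What may go wrong: poor site selectivity of the selenium oxidant (attack at C2–H), over-oxidation, and ionisation of the benzylic esters by the acidic selenium species. The fallback sets out from 23 and comes back at 25, bypassing 24. Ene-type chlorination of the isopropenyl group with Ca(OCl)2 and solid CO2 in CH2Cl2/H2O at 0 °C should give the allylic chloride (1R)-1-[(2R,3S)-2-(3-chloroprop-1-en-2-yl)-3-[(3-methylbutanoyl)oxy]-2,3-dihydro-1-benzofuran-5-yl]ethyl (2R)-2-methylbutanoate F4, and Ganem oxidation of F4 with trimethylamine N-oxide in DMSO at rt should give the enal 25 directly.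

**Further compounds**

F1 | step 10 | (1R)-1-(2-bromo-3-formyl-4-hydroxyphenyl)ethyl (2R)-2-methylbutanoate | CC[C@@H](C)C(=O)O[C@H](C)c1ccc(O)c(C=O)c1Br
F2 | step 10 | (1R)-1-[(2S,3R)-4-bromo-3-hydroxy-2-(prop-1-en-2-yl)-2,3-dihydro-1-benzofuran-5-yl]ethyl (2R)-2-methylbutanoate | C=C(C)[C@@H]1Oc2ccc([C@@H](C)OC(=O)[C@H](C)CC)c(Br)c2[C@H]1O
F3 | step 9 | (2R)-3-methyl-2-[(triethylsilyl)oxy]but-3-en-1-ol | C=C(C)[C@@H](O[Si](CC)(CC)CC)CO
F4 | step 13 | (1R)-1-[(2R,3S)-2-(3-chloroprop-1-en-2-yl)-3-[(3-methylbutanoyl)oxy]-2,3-dihydro-1-benzofuran-5-yl]ethyl (2R)-2-methylbutanoate | C=C(CCl)[C@H]1Oc2ccc([C@@H](C)OC(=O)[C@H](C)CC)cc2[C@@H]1OC(=O)CC(C)C
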